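(The runs stem from a simulated flask from invented constants, noise included.)

**The question.** You asked for a quick number: which set-up keeps most of the converted L as Q, and your hunch favours the slow dosing of E.

| flask | L | E | remark | time |
|---|---|---|---|---|
| north-west | 0.050 M | 0.090 M | run made earlier |  |
| south | 0.025 M | 0.090 M | run made earlier |  |
| west | 0.038 M | 0.090 M | run made earlier |  |
| east | 0.050 M | 0.18 M | run made earlier |  |
| noon | 0.050 M | 0.0900 M | one stirred flow tank at steady state, fed with the mixture as stated, mean residence time 6.0 h |  |
| dusk | 0.050 M | 0.0900 M | a tube with plug flow, the mixed feed as stated, residence time 6.0 h | 6.0 h |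
| winter | 0.050 M | 0.0900 M (fed, over 4.80 h) | all but E at the start; E goes in evenly over 4.80 h, the run ends at 6.0 h | 6.0 h |
| midnight | 0.050 M | 0.0900 M | everything together in a closed stirred flask, run for 6.0 h | 6.0 h |

| run | time / h | Q / % | J / % |
|---|---|---|---|
| north-west | 0.833 | 11.2 | 0.6 |
| north-west | 2.00 | 21.7 | 2.4 |
| north-west | 4.00 | 30.4 | 5.9 |
| north-west | 6.00 | 34.8 | 9.0 |
| south | 0.500 | 7.5 | 0.4 |
| south | 1.00 | 13.0 | 0.6 |
| south | 2.50 | 24.2 | 2.7 |
| south | 6.00 | 36.0 | 8.3 |
| west | 1.50 | 16.9 | 1.3 |
| west | 3.00 | 25.7 | 3.3 |
| west | 5.00 | 33.0 | 6.8 |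
| west | 6.00 | 35.1 | 8.7 |
| east | 0.833 | 19.0 | 2.3 |
| east | 2.00 | 31.3 | 4.9 |
| east | 4.00 | 38.6 | 12.1 |
| east | 6.00 | 42.6 | 17.5 |

(standard deviation of a reading: 0.5 percentage points)

- the stated concentrations are those of everything mixed, before any reaction; amounts are the same in each set-up
- the feed brings no volume worth counting
- the earlier runs were made in a closed, stirred flask

1. the set-up with the highest share of Q in all that became Q or J or X, at the outlet or at the end ("none" if the first two lie within 2 percentage points) (noon / dusk / winter / midnight / none)
2. share of Q in all that became Q or J or X, at the outlet or at the end, noon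
3. share of Q in all that became Q or J or X, at the outlet or at the end, dusk
4. share of Q in all that became Q or J or X, at the outlet or at the end, winter
5. share of Q in all that became Q or J or X, at the outlet or at the end, midnight

**The balance.** We write the balance of L, the reagent charged in the smaller amount, in fractions of the charge: L left, a, plus Q, J and X makes 1. X goes unread, so we take it as small. If both additions are first order in E, E drops out of the ratio of their rates, and each unit of L lost makes J at s·Q/a. Here s is the selectivity factor, the rate constant of Q to J over that of L to Q. The east run between its second and last readings gives s = 0.740, a reading with their scatter.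

**Two rules.** In a flask without back-mixing, Q = (a^s − a)/(1 − s). In a tank, the share of Q is 1/(1 + s(1 − a)/a). The last north-west reading, with X taken as small, leaves a = 56.2%, so our share for midnight is 79.8%.

**The forecast.** It says winter, with noon 71%, dusk 77%, winter 84% and midnight 77%, so its midnight stands lower than ours. Its ground for winter: “slow feed gives less E-time”.

**The outcome.** Winter gives the highest share: noon 75.1%, dusk 81.9%, winter 86.0%, midnight 81.9%.

    E + J → X + G (k = 0.0413 M⁻¹ h⁻¹)
    E + Q → J + G (k = 1.23 M⁻¹ h⁻¹)
    L + E → Q + G (k = 1.79 M⁻¹ h⁻¹)
    2 E → D (k = 1.01 M⁻¹ h⁻¹)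

**Two flasks.** Winter ends with 65.7% of its L left, and the first rule with s turns that into 85.0%, against 86.0%. Noon keeps 67.4% of its L, and the tank rule gives 73.7%, against 75.1%. The length of the run is part of why winter's share stands at 86.0%: left for 60.0 h, winter falls to 62.2%.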